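The seven-membered ring (C1, C5–C10) is traced back to a six-membered one: the array C10(O)–C9=C8(C14), flanked by quaternary C1, is a 2-methylcyclohexanone enlarged by one methylene. A Simmons–Smith/FeCl3 (Saegusa–Ito) sequence on a trans-hydrindanone silyl enol ether inserts C9 between C10 and C8 and leaves the C8=C9 enone in one operation. Because C1 is quaternary, the enol ether can only point toward C8, which fixes the regiochemistry. The precursor, built from (R)-carvone, is the C10=C8 trimethylsilyl enol ether of a trans-hydrindane that already carries the C2 acetate, the silylated C4 isopropyl carbinol and the C6 silyl ether, with all five ring stereocentres in place.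

Key step: step 12

Remark (numbering): daucane numbering is used for every intermediate (C1 quaternary ring-fusion carbon with methyl C15; C2, C3, C4 in the five-membered ring; C5 ring-fusion CH; C6, C7, C8 with methyl C14, C9, C10). α/β refer to a drawing with C15 on the β face.

Remark (chemistry): the tertiary C4 oxygen is carried as a triethylsilyl ether, which should survive FeCl3 and NaOAc/MeOH better than a trimethylsilyl ether and is removed together with the C6 TBS ether. Compound 4 is used as its epimer mixture because C1 is planarised again in step 2.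

Step 1
Reactants: 1 (R)-carvone; 2 iodomethane
Product: 4 α′-methylcarvone (methyl on future C1; mainly trans to isopropenyl), via carvone lithium enolate 3 (not isolated)
Conditions: LiN(i-Pr)2, THF, −78 °C; then MeI, −78 → 0 °C
Reagents that add atoms: iodomethane, CI
Why: Kinetic deprotonation at the α′ carbon gives the cross-conjugated lithium enolate, and its SN2 methylation (enolate alkylation) should occur mainly anti to the C5 isopropenyl group; the configuration of the new centre is irrelevant because it is planarised again in step 2.

Step 2
Reactants: 4 α′-methylcarvone; 5 formaldehyde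
Product: 7 hydroxymethyl ketone (quaternary C1: C15 cis and CH2OH trans to isopropenyl), via tetrasubstituted lithium enolate 6 (not isolated)
Conditions: LiN(i-Pr)2, THF, −78 °C; then CH2O (gas, from cracked paraformaldehyde), −78 °C; AcOH quench
Reagents that add atoms: formaldehyde, C=O
Why: A second kinetic α′-deprotonation gives the tetrasubstituted enolate, and its crossed aldol addition to monomeric formaldehyde should take place anti to the adjacent C5 isopropenyl group, as second alkylations of 6-alkylcarvones do, which sets quaternary C1 with C15 cis and the C2 carbon trans to the C5 substituent, the arrangement needed for the trans ring fusion.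

Step 3
Reactants: 7 hydroxymethyl ketone
Product: 8 formyl ketone (C2 aldehyde on quaternary C1)
Conditions: Dess–Martin periodinane, CH2Cl2, 0 °C → rt
Reagents that add atoms: none
Why: Dess–Martin oxidation turns the neopentylic primary alcohol into the non-enolisable aldehyde under neutral conditions, so that neither retro-aldol loss of formaldehyde nor deformylation of the β-keto aldehyde is triggered and no stereocentre is touched.

Step 4
Reactants: 8 formyl ketone
Product: 10 acetyl formyl enone (C4 methyl ketone), via methoxy hydroperoxide 9 (not isolated)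
Conditions: O3, CH2Cl2/MeOH, −78 °C (Sudan Red 7B end point); then Me2S, −78 °C → rt
Reagents that add atoms: ozone, [O-][O+]=O
Why: Ozonolysis with reductive work-up is chemoselective for the electron-rich 1,1-disubstituted isopropenyl double bond over the electron-poor enone double bond when ozone is dosed to an indicator end point, the carbonyl oxide is trapped by methanol and reduced by Me2S to the methyl ketone (C4 with C3), and the neutral medium leaves C5 unepimerised.

Step 5
Reactants: 10 acetyl formyl enone
Product: 12 trans-hydrindane hydroxy diketone (2α-OH; C4 ketone; C10 enone), via methyl ketone lithium enolate 11 (not isolated)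
Conditions: LiN(SiMe3)2, THF (high dilution), −78 → −40 °C; AcOH quench at −78 °C
Reagents that add atoms: none
Why: Kinetic deprotonation of the methyl ketone at C3 is followed by intramolecular aldol addition to the neighbouring non-enolisable aldehyde, which joins the trans-diequatorial C1 and C5 substituents into the trans-fused five-membered ring, and lithium chelation of the aldehyde oxygen to the C10 carbonyl should place the new C2 oxygen cis to C10 and trans to C15 (2α), the cold acetic acid quench preventing dehydration and C5 epimerisation.

Step 6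
Reactants: 12 trans-hydrindane hydroxy diketone; 13 isopropylmagnesium chloride
Product: 14 diol (2α-OH; 4β-OH; 4α-isopropyl)
Conditions: i-PrMgCl (3 equiv), LaCl3·2LiCl, THF, −78 → −20 °C; aq. NH4Cl
Reagents that add atoms: isopropylmagnesium chloride, CC(C)[Mg]Cl
Why: Grignard 1,2-addition, promoted by LaCl3·2LiCl to suppress enolisation and β-hydride reduction, should take place at the C4 cyclopentanone and not at the C10 enone carbonyl, which is shielded by quaternary C1 and C14, and from the α face because the β trajectory is syn-axial to the C15 methyl across the five-membered ring while the 2α magnesium alkoxide sits on the attacked face, which gives 4β-OH and 4α-isopropyl.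

Step 7
Reactants: 14 diol; 15 acetic anhydride
Product: 16 C2 acetate (4β-OH free)
Conditions: Ac2O, pyridine, 4-(dimethylamino)pyridine (cat.), CH2Cl2, 0 °C → rt
Reagents that add atoms: acetic anhydride, CC(=O)OC(C)=O
Why: Nucleophilic-catalysed acylation esterifies the secondary C2 hydroxyl and leaves the tertiary C4 hydroxyl, which is inert under these conditions, so that the acetate of the target is installed without a protecting group and with retention at C2.

Step 8
Reactants: 16 C2 acetate
Product: 17 bis(triethylsilyl) dienol ether (C10-OTES with C10=C8 and C6=C7; 4β-OTES)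
Conditions: Et3SiOTf, Et3N, CH2Cl2, −20 → 0 °C
Reagents that add atoms: triethylsilyl trifluoromethanesulfonate, CC[Si](CC)(CC)OS(=O)(=O)C(F)(F)F
Why: Soft enolisation with silyl triflate and amine silylates the enone oxygen and removes a γ proton from C6, the only enolisable position because C1 is quaternary, to give the linear dienol silyl ether, and the same reagent silylates the tertiary C4 hydroxyl, while the acetate is not enolised at this temperature.

Step 9
Reactants: 17 bis(triethylsilyl) dienol ether
Product: 19 6α-hydroxy enone (4β-OTES), via C6–C7 epoxide 18 (not isolated)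
Conditions: mCPBA, NaHCO3, CH2Cl2, −20 °C; then aq. Na2S2O3/NaHCO3
Reagents that add atoms: m-chloroperbenzoic acid, OOC(=O)c1cccc(Cl)c1
Why: In this vinylogous Rubottom oxidation the peracid should epoxidise the terminal C6=C7 bond of the siloxydiene, since the tetrasubstituted C10=C8 bond is screened on both faces by quaternary C1 and its substituents, from the α face opposite the axial C15 methyl and the 4β silyloxy group, and opening of the allylic epoxide by the enol ether then returns the enone with the 6α hydroxyl.

Step 10
Reactants: 19 6α-hydroxy enone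
Product: 20 6α-TBS ether enone
Conditions: t-BuMe2SiOTf, 2,6-lutidine, CH2Cl2, −78 → 0 °C
Reagents that add atoms: tert-butyldimethylsilyl trifluoromethanesulfonate, CC(C)(C)[Si](C)(C)OS(=O)(=O)C(F)(F)F
Why: Silyl triflate with 2,6-lutidine silylates the hindered secondary C6 hydroxyl, the only free hydroxyl, by O-silylation with retention and without affecting enone or acetate.

Step 11
Reactants: 20 6α-TBS ether enone
Product: 22 trimethylsilyl enol ether (C10=C8; key-step precursor), via C10 lithium enolate 21 (not isolated)
Conditions: LiBH(s-Bu)3, THF, −78 °C; then Me3SiCl, Et3N, −78 → 0 °C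
Reagents that add atoms: chlorotrimethylsilane, C[Si](C)(C)Cl
Why: The bulky trialkylborohydride should add hydride to C7 in a conjugate reduction, as it does with carvone, because 1,2-attack at C10 is blocked by quaternary C1 and C14, and O-silylation of the resulting lithium enolate gives the C10=C8 enol ether regiospecifically, with no new stereocentre since C7 becomes CH2 and C8 stays trigonal, while the hindered acetate should survive at −78 °C.

Step 12
Reactants: 22 trimethylsilyl enol ether; 23 diiodomethane
Product: 26 trans-hydroazulenone (C10 ketone; C8=C9), via siloxycyclopropane 24 (not isolated), via β-chloro ketone 25 (not isolated)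
Conditions: Et2Zn, CH2I2, CH2Cl2, 0 °C → rt; then FeCl3, pyridine, DMF, 0 °C → rt; then NaOAc, MeOH, 60 °C
Reagents that add atoms: diiodomethane, ICI
Why: The zinc carbenoid EtZnCH2I formed from Et2Zn and CH2I2 transfers the C9 methylene in a concerted [2+1] step to the electron-rich C10=C8 enol ether bond (new bonds C9–C8 and C9–C10), FeCl3 then removes the silyl group and oxidises the cyclopropanol oxygen by one electron, the oxygen radical cleaves the internal C8–C10 bond to the tertiary C8 radical, which takes chlorine from a second FeCl3, and NaOAc eliminates HCl through the C9 enolate (E1cB) to leave the C10 ketone conjugated with C8=C9. The closest known reaction type is the Saegusa–Ito one-carbon ring expansion, that is, Simmons–Smith cyclopropanation of a 2-alkylcycloalkanone silyl enol ether followed by FeCl3 opening of the 1-siloxybicyclo[n.1.0]alkane to the cycloalk-2-enone. The transient three-membered ring is closed by cheletropic methylene transfer to the alkene, whereas the seven-membered ring (C1, C5–C10) is not formed by a cyclisation but by homolytic fragmentation of the bond shared by the two rings of the bicyclo[4.1.0]heptane unit, an endocyclic enlargement of the six-membered ring. No stereocentre is created, because C8 and C10 end up trigonal, so the face of cyclopropanation (expected opposite axial C15) and the configuration of the C8 chloride do not matter, and C1, C2, C4, C5 and C6 are neither enolisable nor ionised under these conditions. The selectivity required is regiochemical and is secured by the substrate: quaternary C1 allows the enol ether only toward C8, cleavage of the internal bond gives a tertiary radical and the unstrained seven-membered ketone whereas cleavage of C9–C10 would give a primary radical, and only the C9 protons are acidified by the carbonyl, so HCl is lost toward C9. The acetate, the TBS ether and the tertiary TES ether should tolerate the zinc reagent, FeCl3 buffered with pyridine in DMF, and the weakly basic NaOAc.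

Step 13
Reactants: 26 trans-hydroazulenone
Product: 27 10β-allylic alcohol
Conditions: NaBH4, CeCl3·7H2O, MeOH, −78 → −40 °C
Reagents that add atoms: none
Why: Luche reduction adds hydride 1,2 to the enone carbonyl, and attack should come from the α face, anti to the axial C15 methyl on the adjacent quaternary C1, which places the new hydroxyl cis to C15 (10β), while the acetate and the silyl ethers are inert to NaBH4/CeCl3 at low temperature.

Step 14
Reactants: 27 10β-allylic alcohol; 28 benzoyl chloride
Product: 29 10β-benzoate
Conditions: BzCl, pyridine, 4-(dimethylamino)pyridine (cat.), CH2Cl2, 0 °C → rt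
Reagents that add atoms: benzoyl chloride, O=C(Cl)c1ccccc1
Why: Nucleophilic-catalysed O-acylation with benzoyl chloride esterifies the only free hydroxyl, the neopentylic allylic C10-OH, with retention of configuration.

Step 15
Reactants: 29 10β-benzoate
Product: 30 4β,6α-diol
Conditions: HF·pyridine, pyridine, THF, 0 °C → rt
Reagents that add atoms: none
Why: Buffered fluoride cleaves the secondary TBS ether at C6 and the tertiary TES ether at C4 in one desilylation, and because the medium is neither basic nor strongly acidic the acetate and benzoate should neither migrate nor ionise.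

Step 16
Reactants: 30 4β,6α-diol; 31 angelic acid
Product: 32 target CNP0248576.1
Conditions: angelic acid, 2,4,6-trichlorobenzoyl chloride, Et3N, toluene, rt; then 30, 80 °C
Reagents that add atoms: angelic acid, C/C=C(/C)C(=O)O
Why: Yamaguchi-type esterification through the mixed anhydride with 2,4,6-trichlorobenzoic acid, run without a nucleophilic catalyst, should acylate the secondary 6α hydroxyl with retention while the tertiary C4 hydroxyl stays free, and it avoids the isomerisation of the (Z)-angeloyl unit to the (E)-tigloyl unit that base or nucleophilic catalysts cause.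

Compound list
1 | (R)-carvone, (5R)-2-methyl-5-(prop-1-en-2-yl)cyclohex-2-en-1-one | CC(=C)[C@@H]1CC=C(C)C(=O)C1 | starting material
2 | iodomethane | CI | starting material
3 | carvone α′ lithium enolate (cross-conjugated; not isolated) | CC(=C)[C@@H]1CC=C(C)C(O[Li])=C1 | intermediate
4 | α′-methylcarvone (6-methylcarvone; drawn as the major epimer, methyl trans to isopropenyl; used as the epimer mixture) | CC(=C)[C@@H]1CC=C(C)C(=O)[C@H]1C | intermediate
5 | formaldehyde | C=O | starting material
6 | tetrasubstituted lithium enolate of 4 (not isolated) | CC(=C)[C@@H]1CC=C(C)C(O[Li])=C1C | intermediate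
7 | hydroxymethyl ketone: 6-(hydroxymethyl)-6-methylcarvone, C15 methyl cis and CH2OH (C2) trans to isopropenyl | CC(=C)[C@@H]1CC=C(C)C(=O)[C@@]1(C)CO | intermediate
8 | formyl ketone: 6-formyl-6-methylcarvone, CHO trans to isopropenyl | CC(=C)[C@@H]1CC=C(C)C(=O)[C@@]1(C)C=O | intermediate
9 | α-methoxy hydroperoxide from methanol trapping of the carbonyl oxide (C4 epimers; not isolated) | COC(C)(OO)[C@@H]1CC=C(C)C(=O)[C@@]1(C)C=O | intermediate
10 | acetyl formyl enone: 5-acetyl-6-formyl-2,6-dimethylcyclohex-2-en-1-one (carvone numbering), acetyl and formyl trans | CC(=O)[C@@H]1CC=C(C)C(=O)[C@@]1(C)C=O | intermediate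
11 | lithium enolate of the methyl ketone of 10 (C3=C4; not isolated) | C=C(O[Li])[C@@H]1CC=C(C)C(=O)[C@@]1(C)C=O | intermediate
12 | trans-hydrindane hydroxy diketone: 1β-CH3, 5α-H, 2α-OH, C4 ketone, C10 ketone conjugated with C8=C7 (C14 on C8) | O=C1C(C)=CC[C@@H]2[C@]1(C)[C@@H](O)CC2=O | intermediate
13 | isopropylmagnesium chloride | CC(C)[Mg]Cl | starting material
14 | diol: as 12 with 4β-OH and 4α-isopropyl at C4 | O=C1C(C)=CC[C@@H]2[C@]1(C)[C@@H](O)C[C@@]2(O)C(C)C | intermediate
15 | acetic anhydride | CC(=O)OC(C)=O | starting material
16 | 2α-acetate of 14 (4β-OH free) | O=C1C(C)=CC[C@@H]2[C@]1(C)[C@@H](OC(C)=O)C[C@@]2(O)C(C)C | intermediate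
17 | C10 triethylsilyl dienol ether (C10=C8, C6=C7) with 2α-OAc and 4β-OTES | CC[Si](CC)(CC)OC1=C(C)C=C[C@@H]2[C@]1(C)[C@@H](OC(C)=O)C[C@@]2(O[Si](CC)(CC)CC)C(C)C | intermediate
18 | 6α,7α-epoxide of 17 (not isolated) | CC[Si](CC)(CC)OC1=C(C)[C@@H]2O[C@@H]2[C@@H]3[C@]1(C)[C@@H](OC(C)=O)C[C@@]3(O[Si](CC)(CC)CC)C(C)C | intermediate
19 | 6α-hydroxy enone (C10 ketone, C8=C7; 2α-OAc, 4β-OTES) | O=C1C(C)=C[C@H](O)[C@@H]2[C@]1(C)[C@@H](OC(C)=O)C[C@@]2(O[Si](CC)(CC)CC)C(C)C | intermediate
20 | 6α-TBS ether of 19 | O=C1C(C)=C[C@H](O[Si](C)(C)C(C)(C)C)[C@@H]2[C@]1(C)[C@@H](OC(C)=O)C[C@@]2(O[Si](CC)(CC)CC)C(C)C | intermediate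
21 | C10 lithium enolate (C10=C8) from conjugate reduction of 20 (not isolated) | [Li]OC1=C(C)C[C@H](O[Si](C)(C)C(C)(C)C)[C@@H]2[C@]1(C)[C@@H](OC(C)=O)C[C@@]2(O[Si](CC)(CC)CC)C(C)C | intermediate
22 | key-step precursor: trans-hydrindanone trimethylsilyl enol ether (C10=C8) with 2α-OAc, 4β-OTES, 6α-OTBS | C[Si](C)(C)OC1=C(C)C[C@H](O[Si](C)(C)C(C)(C)C)[C@@H]2[C@]1(C)[C@@H](OC(C)=O)C[C@@]2(O[Si](CC)(CC)CC)C(C)C | intermediate
23 | diiodomethane | ICI | starting material
24 | siloxycyclopropane: C9 bridging C8 and C10 (1-siloxybicyclo[4.1.0]heptane unit; drawn with C9 on the α face; not isolated) | C[Si](C)(C)O[C@@]12C[C@]1(C)C[C@H](O[Si](C)(C)C(C)(C)C)[C@@H]3[C@]2(C)[C@@H](OC(C)=O)C[C@@]3(O[Si](CC)(CC)CC)C(C)C | intermediate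
25 | β-chloro ketone: seven-membered C10 ketone with C9 methylene and chlorine on C8 (C8 epimers; not isolated) | O=C1CC(C)(Cl)C[C@H](O[Si](C)(C)C(C)(C)C)[C@@H]2[C@]1(C)[C@@H](OC(C)=O)C[C@@]2(O[Si](CC)(CC)CC)C(C)C | intermediate
26 | key-step product: trans-hydroazulenone, C10 ketone conjugated with C8=C9, 2α-OAc, 4β-OTES, 6α-OTBS | CC(C)(C)[Si](C)(C)O[C@H]1CC(C)=CC(=O)[C@@]2(C)[C@@H](OC(C)=O)C[C@@](O[Si](CC)(CC)CC)(C(C)C)[C@H]12 | intermediate
27 | 10β-allylic alcohol (2α-OAc, 4β-OTES, 6α-OTBS) | CC(C)(C)[Si](C)(C)O[C@H]1CC(C)=C[C@H](O)[C@@]2(C)[C@@H](OC(C)=O)C[C@@](O[Si](CC)(CC)CC)(C(C)C)[C@H]12 | intermediate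
28 | benzoyl chloride | O=C(Cl)c1ccccc1 | starting material
29 | 10β-benzoate of 27 | CC(C)(C)[Si](C)(C)O[C@H]1CC(C)=C[C@H](OC(=O)c2ccccc2)[C@@]2(C)[C@@H](OC(C)=O)C[C@@](O[Si](CC)(CC)CC)(C(C)C)[C@H]12 | intermediate
30 | 2α-acetoxy-10β-benzoyloxydauc-8-ene-4β,6α-diol | O[C@H]1CC(C)=C[C@H](OC(=O)c2ccccc2)[C@@]2(C)[C@@H](OC(C)=O)C[C@@](O)(C(C)C)[C@H]12 | intermediate
31 | angelic acid, (Z)-2-methylbut-2-enoic acid | C/C=C(/C)C(=O)O | starting material
32 | CNP0248576.1: 2α-acetoxy-6α-angeloyloxy-10β-benzoyloxy-4β-hydroxydauc-8-ene | C/C=C(/C)C(=O)O[C@H]1CC(C)=C[C@H](OC(=O)c2ccccc2)[C@@]2(C)[C@@H](OC(C)=O)C[C@@](O)(C(C)C)[C@H]12 | target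

Total step count: 16. Longest linear sequence: 16 steps, from (R)-carvone 1 to 32.

Steps most likely to fail

Step 12 (key step). What may go wrong: methylene transfer to the tetrasubstituted enol ether next to quaternary C1 may be slow, so that Lewis-acidic zinc halides hydrolyse the enol ether before it is cyclopropanated; or the external cyclopropane bond may cleave in competition. Fallback (diazoalkane homologation followed by dehydrogenation): starting from 22, mild acid hydrolysis (aq. oxalic acid, THF) gives the saturated trans-hydrindanone F1 as C8 epimers. Me3SiCHN2 with BF3·OEt2 in CH2Cl2 at −78 °C then inserts one carbon with migration of the less substituted C8 (Tiffeneau–Demjanov-type homologation) to give the cycloheptanone F2, which can enolise only toward C9. Dehydrogenation with IBX in DMSO returns to enone 26.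

Step 9. What may go wrong: oxygen transfer with the wrong regiochemistry, that is, attack on the C10=C8 enol ether bond and hydroxylation of C8 instead of C6. Fallback (C–H oxidation and directed reduction in place of electrophilic hydroxylation): starting from 16, allylic oxidation of the C6 methylene with Pd(OH)2/C, t-BuOOH and K2CO3 in CH2Cl2 gives the ene-dione F3. Me4NBH(OAc)3 in MeCN/AcOH (Evans–Saksena reduction) should reduce only the C6 ketone, by delivery of hydride from the 4β-hydroxyl to the β face, and give the 4β,6α-diol enone F4. t-BuMe2SiOTf/2,6-lutidine at −78 °C silylates the secondary hydroxyl to give the 6α-TBS ether F5, and Et3SiOTf/2,6-lutidine then silylates the tertiary hydroxyl, which returns to 20.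

Step 5. What may go wrong: insufficient chelate control in the ring closure, so that the C2 carbinol forms with the 2β configuration or as a mixture; dehydration of the aldol is the second concern. Fallback (C2 configuration set by directed reduction instead of by the aldol): starting from 10, the cyclisation is run as in step 5 and the epimeric aldol F6 is carried on. i-PrMgCl/LaCl3·2LiCl gives the 2-epi diol F7, and Dess–Martin oxidation of its secondary hydroxyl gives the hydroxy dione F8. Me4NBH(OAc)3 then delivers hydride from the 4β-hydroxyl to the β face of C2, which returns to diol 14.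

Further compounds
F1 | step 12 | saturated trans-hydrindan-10-one (C8 epimers; 2α-OAc, 4β-OTES, 6α-OTBS) | O=C1C(C)C[C@H](O[Si](C)(C)C(C)(C)C)[C@@H]2[C@]1(C)[C@@H](OC(C)=O)C[C@@]2(O[Si](CC)(CC)CC)C(C)C
F2 | step 12 | ring-enlarged saturated cycloheptanone (C10 ketone, C9 methylene, C8 epimers) | O=C1CC(C)C[C@H](O[Si](C)(C)C(C)(C)C)[C@@H]2[C@]1(C)[C@@H](OC(C)=O)C[C@@]2(O[Si](CC)(CC)CC)C(C)C
F3 | step 9 | ene-dione (C6 and C10 ketones, C7=C8; 2α-OAc, 4β-OH) | O=C1C(C)=CC(=O)[C@@H]2[C@]1(C)[C@@H](OC(C)=O)C[C@@]2(O)C(C)C
F4 | step 9 | 4β,6α-diol enone (2α-OAc) | O=C1C(C)=C[C@H](O)[C@@H]2[C@]1(C)[C@@H](OC(C)=O)C[C@@]2(O)C(C)C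
F5 | step 9 | 6α-TBS ether with free 4β-OH | O=C1C(C)=C[C@H](O[Si](C)(C)C(C)(C)C)[C@@H]2[C@]1(C)[C@@H](OC(C)=O)C[C@@]2(O)C(C)C
F6 | step 5 | 2β-hydroxy epimer of 12 | O=C1C(C)=CC[C@@H]2[C@]1(C)[C@H](O)CC2=O
F7 | step 5 | 2β-hydroxy epimer of 14 | O=C1C(C)=CC[C@@H]2[C@]1(C)[C@H](O)C[C@@]2(O)C(C)C
F8 | step 5 | 4β-hydroxy-4α-isopropyl 2,10-dione | O=C1C(C)=CC[C@@H]2[C@]1(C)C(=O)C[C@@]2(O)C(C)C
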